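The bond cut that carries the plan is C4a–C5 of the isoquinoline benzene ring. This C6/C8 meta-dioxygenated ring (C4a, C5, C6, C7, C8, C8a) is read as a folded 1,3,5-tricarbonyl chain C4a–C8a–C8–C7–C6–C5 whose terminal carbon C5 already carries the naphthalene. In one operation, base unmasks that triketone from a 4-pyranone and an intramolecular aldol condensation closes and aromatises the ring, so the hindered C5–C1' biaryl bond is made by a carbanion adding to a ketone. The precursor is an N-Boc (5S,7S)-5,7-dimethyltetrahydropyrano[3,2-c]pyridin-4-one carrying the naphthylmethyl group at C2; Boc is chosen because it also directs the trans-selective methylation.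

Key step: step 12

Assumption: the target SMILES fixes only C1 and C3 (both S) and leaves the C5–C1' axis open, so either atropisomer of the (1S,3S) compound satisfies it; if both form they are diastereomers and would be separated by chromatography at compound 24 or 25.

Step 1
Reactants: 1 tert-butyl (2S)-2-methyl-4-oxopiperidine-1-carboxylate
Product: 2 tert-butyl (2S)-2-methyl-4-methylidenepiperidine-1-carboxylate
Conditions: Ph3PCH3Br, KOtBu, THF, 0 °C to rt
Reagents that add atoms: methyltriphenylphosphonium bromide, C[P+](c1ccccc1)(c1ccccc1)c1ccccc1.[Br-]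
Why: Wittig methylenation masks the ketone as an exocyclic alkene that tolerates organolithium chemistry and places no axial substituent on C4, while the C2 stereocentre, which is not alpha to the carbonyl, is left untouched.

Step 2
Reactants: 2 tert-butyl (2S)-2-methyl-4-methylidenepiperidine-1-carboxylate
Product: 4 tert-butyl (2S,6S)-2,6-dimethyl-4-methylidenepiperidine-1-carboxylate (2,6-trans), via 2-lithio carbamate 3 (not isolated)
Conditions: s-BuLi, TMEDA, Et2O, −78 °C; then Me2SO4, −78 °C to rt
Reagents that add atoms: dimethyl sulfate, COS(=O)(=O)OC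
Why: Carbamate-directed alpha-lithiation and alkylation: the existing methyl group sits axial to avoid allylic 1,3-strain with the Boc group, the equatorial C6 proton is removed under complex-induced proximity, and methylation with retention should set the new centre trans, giving the C2-symmetric (2S,6S) isomer.

Step 3
Reactants: 4 tert-butyl (2S,6S)-2,6-dimethyl-4-methylidenepiperidine-1-carboxylate
Product: 6 tert-butyl (2S,6S)-2,6-dimethyl-4-oxopiperidine-1-carboxylate, via spiro ozonide 5 (not isolated)
Conditions: O3, CH2Cl2, −78 °C; then Me2S, −78 °C to rt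
Reagents that add atoms: ozone, [O-][O+]=O
Why: Ozonolysis of the 1,1-disubstituted alkene with reductive work-up should return the ketone under neutral conditions that leave the carbamate and both stereocentres untouched.

Step 4
Reactants: 7 N,N-diethyl-2-methoxybenzamide
Product: 10 N,N-diethyl-2-methoxy-6-(2-methylprop-2-en-1-yl)benzamide, via aryllithium 8 (not isolated), via arylmagnesium bromide 9 (not isolated)
Conditions: s-BuLi, TMEDA, THF, −78 °C; MgBr2·OEt2, −78 to 0 °C; then 3-bromo-2-methylpropene, 0 °C to rt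
Reagents that add atoms: 3-bromo-2-methylprop-1-ene, C=C(C)CBr
Why: Directed ortho-metalation occurs next to the tertiary amide, the stronger director, and transmetalation to magnesium before allylation keeps the basic aryl anion from deprotonating the acidic benzylic position of the product.

Step 5
Reactants: 10 N,N-diethyl-2-methoxy-6-(2-methylprop-2-en-1-yl)benzamide
Product: 11 8-methoxy-3-methylnaphthalen-1-ol
Conditions: LiN(i-Pr)2 (LDA, 2.2 equiv), THF, −78 °C to rt; then 1 M HCl
Reagents that add atoms: none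
Why: Anionic ring annulation of an ortho-allyl benzamide: the benzylic allyl anion adds through its terminal carbon to the amide carbonyl, and loss of diethylamide with tautomerisation gives the 1-naphthol, so the peri-dioxygenation and the 3-methyl group are fixed by construction.

Step 6
Reactants: 11 8-methoxy-3-methylnaphthalen-1-ol
Product: 12 1,8-dimethoxy-3-methylnaphthalene
Conditions: MeI, K2CO3, DMF, 40 °C
Reagents that add atoms: iodomethane, CI
Why: Williamson O-methylation of the naphthol, which has no competing nucleophilic site.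

Step 7
Reactants: 12 1,8-dimethoxy-3-methylnaphthalene
Product: 13 1-bromo-4,5-dimethoxy-2-methylnaphthalene
Conditions: NBS, MeCN, 0 °C to rt, dark
Reagents that add atoms: N-bromosuccinimide, O=C1CCC(=O)N1Br
Why: Electrophilic aromatic bromination should go to C4 of 12, the alpha position para to a methoxy group that is additionally activated by the ortho methyl group, in preference to C5, which lacks that extra activation.

Step 8
Reactants: 13 1-bromo-4,5-dimethoxy-2-methylnaphthalene
Product: 14 ethyl 2-(4,5-dimethoxy-2-methylnaphthalen-1-yl)acetate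
Conditions: BrZnCH2CO2Et (preformed THF solution), Pd2(dba)3 (cat.), XPhos (cat.), THF, 65 °C
Reagents that add atoms: (2-ethoxy-2-oxoethyl)zinc bromide, CCOC(=O)C[Zn]Br
Why: Negishi-type coupling of a Reformatsky reagent (ester alpha-arylation), in which the bulky biaryl phosphine lets zerovalent palladium insert into the hindered, electron-rich bromide and the zinc enolate avoids Claisen side reactions.

Step 9
Reactants: 14 ethyl 2-(4,5-dimethoxy-2-methylnaphthalen-1-yl)acetate
Product: 15 2-(4,5-dimethoxy-2-methylnaphthalen-1-yl)acetic acid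
Conditions: LiOH, THF/MeOH/H2O, rt; then 1 M HCl
Reagents that add atoms: lithium hydroxide, [Li+].[OH-]
Why: Saponification of an unhindered ethyl ester; the basic conditions avoid any carbocation that could alkylate the electron-rich naphthalene.

Step 10
Reactants: 15 2-(4,5-dimethoxy-2-methylnaphthalen-1-yl)acetic acid; 16 Meldrum's acid
Product: 17 5-[2-(4,5-dimethoxy-2-methylnaphthalen-1-yl)-1-hydroxyethylidene]-2,2-dimethyl-1,3-dioxane-4,6-dione
Conditions: DCC, DMAP, CH2Cl2, 0 °C to rt; aq. KHSO4 wash
Reagents that add atoms: none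
Why: Carbodiimide activation with DMAP acyl transfer is the standard C-acylation of Meldrum's acid and gives the acyl derivative as its stable enol.

Step 11
Reactants: 6 tert-butyl (2S,6S)-2,6-dimethyl-4-oxopiperidine-1-carboxylate; 17 5-[2-(4,5-dimethoxy-2-methylnaphthalen-1-yl)-1-hydroxyethylidene]-2,2-dimethyl-1,3-dioxane-4,6-dione
Product: 21 tert-butyl (5S,7S)-2-[(4,5-dimethoxy-2-methylnaphthalen-1-yl)methyl]-5,7-dimethyl-4-oxo-4,5,7,8-tetrahydro-6H-pyrano[3,2-c]pyridine-6-carboxylate, via morpholine enamine 18 (not isolated), via acylketene 19 (not isolated), via vinylogous amide 20 (not isolated)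
Conditions: morpholine, p-TsOH (cat.), toluene, reflux (Dean–Stark), then evaporate; 17 added slowly, toluene, 110 °C; then AcOH, 60 °C
Reagents that add atoms: none
Why: The C2-symmetric ketone can give only one enamine, thermolysis of 17 releases acetone and CO2 to form acylketene 19, which C-acylates the enamine to vinylogous amide 20, and mild acid lets the enol oxygen displace morpholine by 6-endo addition–elimination, the known enamine–acylketene route to 4-pyranones.

Step 12
Reactants: 21 tert-butyl (5S,7S)-2-[(4,5-dimethoxy-2-methylnaphthalen-1-yl)methyl]-5,7-dimethyl-4-oxo-4,5,7,8-tetrahydro-6H-pyrano[3,2-c]pyridine-6-carboxylate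
Product: 23 tert-butyl (1S,3S)-5-(4,5-dimethoxy-2-methylnaphthalen-1-yl)-6,8-dihydroxy-1,3-dimethyl-3,4-dihydroisoquinoline-2(1H)-carboxylate, via triketone 22 (not isolated)
Conditions: KOH (5 equiv), 1,4-dioxane/H2O (degassed), 60 °C; then AcOH, 0 °C
Reagents that add atoms: potassium hydroxide, [K+].[OH-]
Why: Hydroxide adds to C2 of the pyranone (a vinylogous ester) and the ring opens to the enolate of 1,3,5-triketone 22, in which the former ring oxygen has become the C4a ketone; the C5 methylene, flanked by the naphthalene and the C6 carbonyl, is then deprotonated and adds to C4a, and loss of water with enolisation of the C6 and C8 carbonyls gives the resorcinol irreversibly. The closest known reaction type is the base-induced conversion of 4-pyranones and 1,3,5-triketones into resorcinols, together with arene-forming aldol condensations that deliver hindered biaryls. The one new ring, the benzene ring C4a–C5–C6–C7–C8–C8a, closes in a 6-(enolendo)-exo-trig aldol mode. No new stereocentre is created: C1 and C3 are carried through from 21, and the C5–C1' axis forms without control. The selectivity needed is C5-to-C4a closure over the C4-to-C6 aldol, and the substrate secures it because only the former can dehydrate to an arene, whereas the latter gives a bridged aldol that forms reversibly. Integrity of C1 and C3 relies on the carbamate nitrogen being a poor leaving group for beta-elimination at the moderate temperature used.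

Step 13
Reactants: 23 tert-butyl (1S,3S)-5-(4,5-dimethoxy-2-methylnaphthalen-1-yl)-6,8-dihydroxy-1,3-dimethyl-3,4-dihydroisoquinoline-2(1H)-carboxylate
Product: 24 tert-butyl (1S,3S)-5-(4,5-dimethoxy-2-methylnaphthalen-1-yl)-6,8-dimethoxy-1,3-dimethyl-3,4-dihydroisoquinoline-2(1H)-carboxylate
Conditions: MeI, K2CO3, DMF, rt to 40 °C
Reagents that add atoms: iodomethane, CI
Why: Williamson methylation of both phenols, with the carbamate keeping nitrogen from being alkylated.

Step 14
Reactants: 24 tert-butyl (1S,3S)-5-(4,5-dimethoxy-2-methylnaphthalen-1-yl)-6,8-dimethoxy-1,3-dimethyl-3,4-dihydroisoquinoline-2(1H)-carboxylate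
Product: 25 (1S,3S)-5-(4,5-dimethoxy-2-methylnaphthalen-1-yl)-6,8-dimethoxy-1,3-dimethyl-1,2,3,4-tetrahydroisoquinoline
Conditions: HCl (4 M in 1,4-dioxane), 0 °C to rt; then aq. NaHCO3
Reagents that add atoms: none
Why: Acidolysis of the tert-butyl carbamate releases 2-methylpropene and CO2 and should leave the aryl methyl ethers, the biaryl bond and both stereocentres unchanged.

Compound list
1 | tert-butyl (2S)-2-methyl-4-oxopiperidine-1-carboxylate | O=C1C[C@H](C)N(C(=O)OC(C)(C)C)CC1 | starting material
2 | tert-butyl (2S)-2-methyl-4-methylidenepiperidine-1-carboxylate | C=C1C[C@H](C)N(C(=O)OC(C)(C)C)CC1 | intermediate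
3 | tert-butyl (2S,6S)-2-lithio-6-methyl-4-methylidenepiperidine-1-carboxylate (lithium equatorial, trans to methyl) | C=C1C[C@H](C)N(C(=O)OC(C)(C)C)[C@@H]([Li])C1 | intermediate
4 | tert-butyl (2S,6S)-2,6-dimethyl-4-methylidenepiperidine-1-carboxylate | C=C1C[C@H](C)N(C(=O)OC(C)(C)C)[C@@H](C)C1 | intermediate
5 | tert-butyl (7S,9S)-7,9-dimethyl-1,2,4-trioxa-8-azaspiro[4.5]decane-8-carboxylate | C1OOC2(O1)C[C@H](C)N(C(=O)OC(C)(C)C)[C@@H](C)C2 | intermediate
6 | tert-butyl (2S,6S)-2,6-dimethyl-4-oxopiperidine-1-carboxylate | O=C1C[C@H](C)N(C(=O)OC(C)(C)C)[C@@H](C)C1 | intermediate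
7 | N,N-diethyl-2-methoxybenzamide | CCN(CC)C(=O)c1ccccc1OC | starting material
8 | N,N-diethyl-2-lithio-6-methoxybenzamide | CCN(CC)C(=O)c1c([Li])cccc1OC | intermediate
9 | [2-(diethylcarbamoyl)-3-methoxyphenyl]magnesium bromide | CCN(CC)C(=O)c1c([Mg]Br)cccc1OC | intermediate
10 | N,N-diethyl-2-methoxy-6-(2-methylprop-2-en-1-yl)benzamide | CCN(CC)C(=O)c1c(CC(C)=C)cccc1OC | intermediate
11 | 8-methoxy-3-methylnaphthalen-1-ol | COc1cccc2cc(C)cc(O)c12 | intermediate
12 | 1,8-dimethoxy-3-methylnaphthalene | COc1cccc2cc(C)cc(OC)c12 | intermediate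
13 | 1-bromo-4,5-dimethoxy-2-methylnaphthalene | COc1cccc2c(Br)c(C)cc(OC)c12 | intermediate
14 | ethyl 2-(4,5-dimethoxy-2-methylnaphthalen-1-yl)acetate | CCOC(=O)Cc1c(C)cc(OC)c2c(OC)cccc12 | intermediate
15 | 2-(4,5-dimethoxy-2-methylnaphthalen-1-yl)acetic acid | OC(=O)Cc1c(C)cc(OC)c2c(OC)cccc12 | intermediate
16 | Meldrum's acid (2,2-dimethyl-1,3-dioxane-4,6-dione) | CC1(C)OC(=O)CC(=O)O1 | starting material
17 | 5-[2-(4,5-dimethoxy-2-methylnaphthalen-1-yl)-1-hydroxyethylidene]-2,2-dimethyl-1,3-dioxane-4,6-dione | CC1(C)OC(=O)C(=C(O)Cc2c(C)cc(OC)c3c(OC)cccc23)C(=O)O1 | intermediate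
18 | tert-butyl (2S,6S)-2,6-dimethyl-4-(morpholin-4-yl)-3,6-dihydropyridine-1(2H)-carboxylate | C1(N2CCOCC2)=C[C@H](C)N(C(=O)OC(C)(C)C)[C@@H](C)C1 | intermediate
19 | 4-(4,5-dimethoxy-2-methylnaphthalen-1-yl)-3-oxobut-1-en-1-one | O=C=CC(=O)Cc1c(C)cc(OC)c2c(OC)cccc12 | intermediate
20 | tert-butyl (2S,6S)-3-[4-(4,5-dimethoxy-2-methylnaphthalen-1-yl)-3-oxobutanoyl]-2,6-dimethyl-4-(morpholin-4-yl)-5,6-dihydropyridine-1(2H)-carboxylate | O=C(CC(=O)Cc1c(C)cc(OC)c2c(OC)cccc12)C1=C(N2CCOCC2)C[C@H](C)N(C(=O)OC(C)(C)C)[C@H]1C | intermediate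
21 | tert-butyl (5S,7S)-2-[(4,5-dimethoxy-2-methylnaphthalen-1-yl)methyl]-5,7-dimethyl-4-oxo-4,5,7,8-tetrahydro-6H-pyrano[3,2-c]pyridine-6-carboxylate | O=C1C=C(Cc2c(C)cc(OC)c3c(OC)cccc23)OC2=C1[C@H](C)N(C(=O)OC(C)(C)C)[C@@H](C)C2 | intermediate
22 | tert-butyl (2S,6S)-3-[4-(4,5-dimethoxy-2-methylnaphthalen-1-yl)-3-oxobutanoyl]-2,6-dimethyl-4-oxopiperidine-1-carboxylate (C3 not defined, enolisable) | O=C1C[C@H](C)N(C(=O)OC(C)(C)C)[C@@H](C)C1C(=O)CC(=O)Cc1c(C)cc(OC)c2c(OC)cccc12 | intermediate
23 | tert-butyl (1S,3S)-5-(4,5-dimethoxy-2-methylnaphthalen-1-yl)-6,8-dihydroxy-1,3-dimethyl-3,4-dihydroisoquinoline-2(1H)-carboxylate | Oc1cc(O)c2c(c1-c1c(C)cc(OC)c3c(OC)cccc13)C[C@H](C)N(C(=O)OC(C)(C)C)[C@H]2C | intermediate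
24 | tert-butyl (1S,3S)-5-(4,5-dimethoxy-2-methylnaphthalen-1-yl)-6,8-dimethoxy-1,3-dimethyl-3,4-dihydroisoquinoline-2(1H)-carboxylate | COc1cc(OC)c2c(c1-c1c(C)cc(OC)c3c(OC)cccc13)C[C@H](C)N(C(=O)OC(C)(C)C)[C@H]2C | intermediate
25 | (1S,3S)-5-(4,5-dimethoxy-2-methylnaphthalen-1-yl)-6,8-dimethoxy-1,3-dimethyl-1,2,3,4-tetrahydroisoquinoline | COc1cc(OC)c2c(c1-c1c(C)cc(OC)c3c(OC)cccc13)C[C@H](C)N[C@H]2C | target

Total step count: 14.
Longest linear sequence: 11 steps (steps 4 to 14, from 7 to 25); the piperidone branch (steps 1 to 3) joins at step 11.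

Steps most likely to fail

Step 12. The encumbered naphthylmethyl carbanion of triketone 22 may add to the C4a ketone too slowly, so that retro-Claisen cleavage of the triketone or beta-elimination of the carbamate (which would erode C1 and C3) takes over. The fallback moves the making of the biaryl bond to a cross-coupling, so the aldol aromatisation only has to deliver the unhindered parent ring. Setting out from ketone 6 through its enamine 18, acylation with acetylketene released from commercial 2,2,6-trimethyl-4H-1,3-dioxin-4-one (xylene, 120 °C; then AcOH) should give tert-butyl (5S,7S)-2,5,7-trimethyl-4-oxo-4,5,7,8-tetrahydro-6H-pyrano[3,2-c]pyridine-6-carboxylate F1. The same hydroxide treatment, now with a methyl carbanion, should give tert-butyl (1S,3S)-6,8-dihydroxy-1,3-dimethyl-3,4-dihydroisoquinoline-2(1H)-carboxylate F2. Methylation (MeI, K2CO3, DMF) would give tert-butyl (1S,3S)-6,8-dimethoxy-1,3-dimethyl-3,4-dihydroisoquinoline-2(1H)-carboxylate F3, and NBS in MeCN should brominate para to the C8 methoxy group to give tert-butyl (1S,3S)-5-bromo-6,8-dimethoxy-1,3-dimethyl-3,4-dihydroisoquinoline-2(1H)-carboxylate F4. In parallel, bromide 13 would be converted by bromine–lithium exchange (n-BuLi, THF, −78 °C) into (4,5-dimethoxy-2-methylnaphthalen-1-yl)lithium F5 and then with B(Oi-Pr)3 and aqueous HCl into (4,5-dimethoxy-2-methylnaphthalen-1-yl)boronic acid F6. Suzuki–Miyaura coupling of F4 with F6 (Pd(OAc)2, SPhos, K3PO4, toluene/H2O, 100 °C) would form the C5–C1' bond and come back to the route at compound 24.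

Step 11. Proton transfer from the acidic acyl Meldrum's acid to the basic enamine, or capture of the acylketene by morpholine, may divert the C-acylation. The fallback replaces the enamine acylation by a neutral inverse-demand hetero-Diels–Alder reaction of an enol ether, the known route from acyl Meldrum's acids to 4-pyranones. Setting out from ketone 6, HC(OMe)3 with catalytic PPTS in MeOH should give tert-butyl (2S,6S)-4,4-dimethoxy-2,6-dimethylpiperidine-1-carboxylate F7, and TMSOTf with i-Pr2NEt (CH2Cl2, −20 °C) should remove methanol to give tert-butyl (2S,6S)-4-methoxy-2,6-dimethyl-3,6-dihydropyridine-1(2H)-carboxylate F8. Heating F8 with 17 in toluene at 110 °C should give the cycloadduct tert-butyl (5S,7S)-2-[(4,5-dimethoxy-2-methylnaphthalen-1-yl)methyl]-8a-methoxy-5,7-dimethyl-4-oxo-4a,5,8,8a-tetrahydro-4H-pyrano[3,2-c]pyridine-6(7H)-carboxylate F9. Catalytic p-TsOH in THF at rt would then eliminate methanol and come back to the route at pyranone 21.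

Step 7. Regiocontrol may be lost, with bromine entering C5 of the other ring (also para to a methoxy group) or entering twice. The fallback inverts the order of steps 6 and 7 so that the free hydroxyl, not the methyl group, decides the site. Setting out from naphthol 11, Bu4NBr3 in CH2Cl2/MeOH at 0 °C should brominate only the phenolic ring para to the hydroxyl and give 4-bromo-8-methoxy-3-methylnaphthalen-1-ol F10. Methylation (MeI, K2CO3, DMF) would then come back to the route at bromide 13.

Further compounds
F1 | step 12 | tert-butyl (5S,7S)-2,5,7-trimethyl-4-oxo-4,5,7,8-tetrahydro-6H-pyrano[3,2-c]pyridine-6-carboxylate | O=C1C=C(C)OC2=C1[C@H](C)N(C(=O)OC(C)(C)C)[C@@H](C)C2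
F2 | step 12 | tert-butyl (1S,3S)-6,8-dihydroxy-1,3-dimethyl-3,4-dihydroisoquinoline-2(1H)-carboxylate | Oc1cc(O)c2c(c1)C[C@H](C)N(C(=O)OC(C)(C)C)[C@H]2C
F3 | step 12 | tert-butyl (1S,3S)-6,8-dimethoxy-1,3-dimethyl-3,4-dihydroisoquinoline-2(1H)-carboxylate | COc1cc(OC)c2c(c1)C[C@H](C)N(C(=O)OC(C)(C)C)[C@H]2C
F4 | step 12 | tert-butyl (1S,3S)-5-bromo-6,8-dimethoxy-1,3-dimethyl-3,4-dihydroisoquinoline-2(1H)-carboxylate | COc1cc(OC)c2c(c1Br)C[C@H](C)N(C(=O)OC(C)(C)C)[C@H]2C
F5 | step 12 | (4,5-dimethoxy-2-methylnaphthalen-1-yl)lithium | [Li]c1c(C)cc(OC)c2c(OC)cccc12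
F6 | step 12 | (4,5-dimethoxy-2-methylnaphthalen-1-yl)boronic acid | OB(O)c1c(C)cc(OC)c2c(OC)cccc12
F7 | step 11 | tert-butyl (2S,6S)-4,4-dimethoxy-2,6-dimethylpiperidine-1-carboxylate | COC1(OC)C[C@H](C)N(C(=O)OC(C)(C)C)[C@@H](C)C1
F8 | step 11 | tert-butyl (2S,6S)-4-methoxy-2,6-dimethyl-3,6-dihydropyridine-1(2H)-carboxylate | COC1=C[C@H](C)N(C(=O)OC(C)(C)C)[C@@H](C)C1
F9 | step 11 | tert-butyl (5S,7S)-2-[(4,5-dimethoxy-2-methylnaphthalen-1-yl)methyl]-8a-methoxy-5,7-dimethyl-4-oxo-4a,5,8,8a-tetrahydro-4H-pyrano[3,2-c]pyridine-6(7H)-carboxylate (4a and 8a not defined) | O=C1C=C(Cc2c(C)cc(OC)c3c(OC)cccc23)OC2(OC)C1[C@H](C)N(C(=O)OC(C)(C)C)[C@@H](C)C2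
F10 | step 7 | 4-bromo-8-methoxy-3-methylnaphthalen-1-ol | COc1cccc2c(Br)c(C)cc(O)c12
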